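**Retrosynthetic overview**
1. The last two steps free the ring-B C7 phenol (silyl ether) and the lactol (acetate) of a fully assembled ester; the lactol carbon is carried as its (3R)-acetate from the point where it is set.
2. The strategy rests on ring A (C1 ester carbon, C2–OH, C3–Me, C4–OMe, C5–H, C6–Me): OH and OMe are meta with a methyl between them, so C2 maps onto a ketene carbon, C3/C4 onto 1-methoxypropyne, C5 onto a diazo carbon and C6/C1 onto an enoate that already carries the ester.
3. Ring A is therefore cut to ring-B (E)-5-diazo-3-methyl-4-oxopent-2-enoate 24 plus 1-methoxypropyne 23 (photo-Wolff benzannulation); the (E)-alkene is required, because a (Z)-ester would capture the ketene internally as a 2-pyranone.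
4. Compound 24 comes from Steglich esterification of ring-B alcohol 13 with diazo acid 20 (biacetyl Wittig, then diazo transfer, which avoids diazoalkanes that would add to the doubly activated alkene).
5. Ring order: the ring-B benzene is bought; its lactone ring closes in step 5 after two directed lithiations, the lactol carbon is set by lipase dynamic kinetic acetylation in step 6, and ring A is formed last in step 14.

Key step: step 14

Assumption: the free lactol of the target epimerises only slowly by ring–chain tautomerism in neutral, aprotic medium at or below 20 °C, so that the (3R) compound can be isolated after a neutral final deacylation.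

**Step 1**
Reactants: 1 3-hydroxy-5-methoxybenzaldehyde
Product: 2 3-methoxy-5-(methoxymethoxy)benzaldehyde
Conditions: MOMCl, iPr2NEt, CH2Cl2, 0 °C to rt
Reagents that add atoms: chloromethyl methyl ether, COCCl
Why: O-alkylation of the phenol (Williamson type) installs the MOM ether, which later acts as the stronger of the two ortho-directing oxygens and is removed by aqueous acid.

**Step 2**
Reactants: 2 3-methoxy-5-(methoxymethoxy)benzaldehyde
Product: 3 1-(dimethoxymethyl)-3-methoxy-5-(methoxymethoxy)benzene
Conditions: HC(OMe)3, MeOH, PPTS (cat.), 40 °C; Et3N quench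
Reagents that add atoms: trimethyl orthoformate, COC(OC)OC
Why: Acid-catalysed acetalisation driven by the orthoformate masks the aldehyde against n-BuLi, and the weak acid should leave the aryl MOM ether intact.

**Step 3**
Reactants: 3 1-(dimethoxymethyl)-3-methoxy-5-(methoxymethoxy)benzene
Product: 6 [4-(dimethoxymethyl)-2-methoxy-6-(methoxymethoxy)phenyl]methanol, via aryllithium 4 (not isolated), via aldehyde 5 (not isolated)
Conditions: n-BuLi, THF, 0 °C; DMF, 0 °C to rt; then MeOH, NaBH4, 0 °C
Reagents that add atoms: N,N-dimethylformamide, CN(C)C=O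
Why: Directed ortho-metalation should occur at the position flanked by both OMe and OMOM (cooperative direction), and formylation followed by borohydride reduction in the same pot gives the benzylic alcohol.

**Step 4**
Reactants: 6 [4-(dimethoxymethyl)-2-methoxy-6-(methoxymethoxy)phenyl]methanol
Product: 7 5-(dimethoxymethyl)-1-methoxy-2-[(4-methoxybenzyloxy)methyl]-3-(methoxymethoxy)benzene
Conditions: NaH, PMBCl, Bu4NI (cat.), DMF, 0 °C to rt
Reagents that add atoms: 4-methoxybenzyl chloride, COc1ccc(CCl)cc1
Why: Williamson etherification gives a PMB ether that tolerates n-BuLi and aqueous acid and can later be removed oxidatively beside a silyl ether and an acylal.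

**Step 5**
Reactants: 7 5-(dimethoxymethyl)-1-methoxy-2-[(4-methoxybenzyloxy)methyl]-3-(methoxymethoxy)benzene
Product: 10 rac-3,7-dihydroxy-5-methoxy-6-[(4-methoxybenzyloxy)methyl]isobenzofuran-1(3H)-one, via aryllithium 8 (not isolated), via lithium carboxylate 9 (not isolated)
Conditions: n-BuLi, THF, –20 to 0 °C; CO2 (g), –78 °C to rt; then 2 M HCl, THF, 45 °C
Reagents that add atoms: carbon dioxide, O=C=O; water, O
Why: A second directed ortho-metalation should go to the site between the acetal and the stronger MOM director, carboxylation places the acid there, and acid hydrolysis unmasks aldehyde and phenol so that the 2-formylbenzoic acid closes (carboxyl oxygen onto the aldehyde) to the racemic lactol.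

**Step 6**
Reactants: 10 rac-3,7-dihydroxy-5-methoxy-6-[(4-methoxybenzyloxy)methyl]isobenzofuran-1(3H)-one
Product: 11 (3R)-3-acetoxy-7-hydroxy-5-methoxy-6-[(4-methoxybenzyloxy)methyl]isobenzofuran-1(3H)-one
Conditions: Burkholderia cepacia lipase (immobilised), vinyl acetate, Et3N (0.2 equiv), toluene, 40 °C
Reagents that add atoms: vinyl acetate, CC(=O)OC=C
Why: Lipase-catalysed transesterification under dynamic kinetic resolution: the lactol enantiomers interconvert through the open formyl acid while the enzyme acetylates one of them, the empirical size rule for secondary alcohols (aryl side large) predicts the (3R)-acetate, and the chelated phenol should not be acylated.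

**Step 7**
Reactants: 11 (3R)-3-acetoxy-7-hydroxy-5-methoxy-6-[(4-methoxybenzyloxy)methyl]isobenzofuran-1(3H)-one
Product: 12 (3R)-3-acetoxy-7-(tert-butyldimethylsilyloxy)-5-methoxy-6-[(4-methoxybenzyloxy)methyl]isobenzofuran-1(3H)-one
Conditions: TBSOTf, 2,6-lutidine, CH2Cl2, –40 to 0 °C
Reagents that add atoms: tert-butyldimethylsilyl trifluoromethanesulfonate, CC(C)(C)[Si](C)(C)OS(=O)(=O)C(F)(F)F
Why: The silyl triflate with a non-nucleophilic base silylates the hindered, hydrogen-bonded phenol without touching the acylal, whose configuration is fixed once acylated.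

**Step 8**
Reactants: 12 (3R)-3-acetoxy-7-(tert-butyldimethylsilyloxy)-5-methoxy-6-[(4-methoxybenzyloxy)methyl]isobenzofuran-1(3H)-one
Product: 13 (3R)-3-acetoxy-7-(tert-butyldimethylsilyloxy)-6-(hydroxymethyl)-5-methoxyisobenzofuran-1(3H)-one
Conditions: DDQ, CH2Cl2/pH 7 phosphate buffer, 0 °C to rt
Reagents that add atoms: none
Why: Oxidative PMB cleavage (hydride abstraction from the more electron-rich anisyl CH2, then hydrolysis) is neutral and should spare the aryl silyl ether, the acylal and the carbonyl-deactivated ring B.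

**Step 9**
Reactants: 14 butane-2,3-dione (threefold excess); 15 methyl (triphenylphosphoranylidene)acetate
Product: 16 methyl (E)-3-methyl-4-oxopent-2-enoate
Conditions: CH2Cl2, rt
Reagents that add atoms: none
Why: Wittig olefination of the activated diketone with a stabilised ylide should give the (E)-enoate, and the excess of dione suppresses double olefination.

**Step 10**
Reactants: 16 methyl (E)-3-methyl-4-oxopent-2-enoate
Product: 19 methyl (E)-5-diazo-3-methyl-4-oxopent-2-enoate, via lithium enolate 17 (not isolated), via trifluoroacetyl diketone 18 (not isolated)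
Conditions: LiN(SiMe3)2, THF, –78 °C; CF3CO2CH2CF3, –78 °C; 1 M HCl work-up; then MsN3, Et3N, H2O (1 equiv), MeCN, rt
Reagents that add atoms: methanesulfonyl azide, CS(=O)(=O)N=[N+]=[N-]
Why: Detrifluoroacetylative diazo transfer (kinetic enolate at the acetyl methyl, Claisen trifluoroacetylation, Regitz-type transfer with loss of the trifluoroacetyl group) is the established entry to unsaturated diazo ketones and uses no diazoalkane.

**Step 11**
Reactants: 19 methyl (E)-5-diazo-3-methyl-4-oxopent-2-enoate
Product: 20 (E)-5-diazo-3-methyl-4-oxopent-2-enoic acid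
Conditions: LiOH·H2O, THF/H2O, 0 °C; cold aq. citric acid to pH 3–4; used at once
Reagents that add atoms: lithium hydroxide, [Li+].[OH-]
Why: Saponification of the unhindered methyl ester is compatible with the base-stable diazo ketone, and acidification with a weak acid avoids protonation of the diazo carbon.

**Step 12**
Reactants: 21 2-chloro-1,1-dimethoxyethane
Product: 23 1-methoxyprop-1-yne, via sodium methoxyacetylide 22 (not isolated)
Conditions: NaNH2 (3 equiv), liquid NH3, –40 °C; then MeI, –60 to –33 °C; taken up in cold ClCH2CH2Cl as a titrated stock solution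
Reagents that add atoms: iodomethane, CI
Why: Double elimination of the chloroacetal with NaNH2 gives the alkoxyacetylide, which is C-methylated in liquid ammonia (acetylide alkylation).

**Step 13**
Reactants: 13 (3R)-3-acetoxy-7-(tert-butyldimethylsilyloxy)-6-(hydroxymethyl)-5-methoxyisobenzofuran-1(3H)-one; 20 (E)-5-diazo-3-methyl-4-oxopent-2-enoic acid
Product: 24 [(3R)-3-acetoxy-7-(tert-butyldimethylsilyloxy)-5-methoxy-1-oxo-1,3-dihydroisobenzofuran-6-yl]methyl (E)-5-diazo-3-methyl-4-oxopent-2-enoate
Conditions: EDC·HCl, DMAP (cat.), CH2Cl2, 0 °C, dark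
Reagents that add atoms: none
Why: Steglich esterification acylates the primary benzylic alcohol under near-neutral conditions that a diazo ketone and an acylal tolerate, and the (E)-acid cannot close to a pseudo-acid.

**Step 14**
Reactants: 24 ring-B (E)-5-diazo-3-methyl-4-oxopent-2-enoate; 23 1-methoxyprop-1-yne (3 equiv)
Product: 29 [(3R)-3-acetoxy-7-(tert-butyldimethylsilyloxy)-5-methoxy-1-oxo-1,3-dihydroisobenzofuran-6-yl]methyl 2-hydroxy-4-methoxy-3,6-dimethylbenzoate, via vinylketene 25 (not isolated), via vinylcyclobutenone 26 (not isolated), via dienylketene 27 (not isolated), via cyclohexadienone 28 (not isolated)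
Conditions: hν (365 nm), ClCH2CH2Cl (0.03 M, degassed), 20 °C; then 80 °C
Reagents that add atoms: none
Why: Irradiation triggers a photochemical Wolff rearrangement to the (E)-vinylketene 25, whose ketene carbon is attacked by the nucleophilic methyl-bearing carbon of the ynol ether in a polarised [2+2] cycloaddition that gives 2-methyl-3-methoxy-4-vinylcyclobutenone 26 and forms C2–C3 and C4–C5. Light or the final warming opens 26 by reversible 4π electrocyclic cleavage to dienylketene 27, which closes ring A by 6π electrocyclisation (C1–C2) and tautomerises through dienone 28 to the phenol; this is the photo-Wolff variant of the Danheiser benzannulation, known for unsaturated α-diazo ketones with alkoxy- and siloxyalkynes. Connectivity fixes every substituent: the former ketone carbon becomes C2–OH, the alkyne supplies C3–Me and C4–OMe, the diazo carbon becomes C5–H and the enoate carbons become C6–Me and the ester-bearing C1. No stereocentre is created (the sp3 centres of 26 and 28 are erased on aromatisation) and the ring-B acylal is a spectator under these neutral conditions. The regiochemistry needed is secured by the polarity match between the ketene carbon and the β-carbon of the ynol ether, and the (E)-alkene holds the ester carbonyl away from the ketene, which a (Z)-ester would capture as a 6-alkoxy-2-pyranone. Light of 365 nm addresses the diazo ketone band and should leave the phthalide and benzoate chromophores unexcited; the ester on the vinylketene is the untested element and should make the ketene more, not less, electrophilic towards the electron-rich alkyne.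

**Step 15**
Reactants: 29 silyl-protected ring-A/ring-B ester
Product: 30 [(3R)-3-acetoxy-7-hydroxy-5-methoxy-1-oxo-1,3-dihydroisobenzofuran-6-yl]methyl 2-hydroxy-4-methoxy-3,6-dimethylbenzoate
Conditions: HF·pyridine, pyridine, THF, 0 °C to rt
Reagents that add atoms: none
Why: Fluoride-mediated Si–O cleavage of the aryl silyl ether under buffered acidic conditions should leave the acylal acetate (a destabilised oxocarbenium precursor), the lactone and the hindered benzyl ester untouched.

**Step 16**
Reactants: 30 [(3R)-3-acetoxy-7-hydroxy-5-methoxy-1-oxo-1,3-dihydroisobenzofuran-6-yl]methyl 2-hydroxy-4-methoxy-3,6-dimethylbenzoate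
Product: 31 [(3R)-3,7-dihydroxy-5-methoxy-1-oxo-1,3-dihydroisobenzofuran-6-yl]methyl 2-hydroxy-4-methoxy-3,6-dimethylbenzoate
Conditions: Burkholderia cepacia lipase (immobilised), n-BuOH, t-BuOMe, 20 °C; filtration, evaporation below 20 °C
Reagents that add atoms: none
Why: Lipase-catalysed alcoholysis cleaves the acetyl C–O bond and not the C3–O bond, so the lactol is freed with retention, the (3R)-acetate is the enantiomer the same enzyme accepts, and the neutral non-aqueous medium limits ring–chain epimerisation.

**Compound list**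
1 | 3-hydroxy-5-methoxybenzaldehyde | COc1cc(O)cc(C=O)c1 | starting material
2 | 3-methoxy-5-(methoxymethoxy)benzaldehyde | COCOc1cc(OC)cc(C=O)c1 | intermediate
3 | 1-(dimethoxymethyl)-3-methoxy-5-(methoxymethoxy)benzene | COCOc1cc(OC)cc(C(OC)OC)c1 | intermediate
4 | [4-(dimethoxymethyl)-2-methoxy-6-(methoxymethoxy)phenyl]lithium | [Li]c1c(OC)cc(C(OC)OC)cc1OCOC | intermediate
5 | 4-(dimethoxymethyl)-2-methoxy-6-(methoxymethoxy)benzaldehyde | COCOc1cc(C(OC)OC)cc(OC)c1C=O | intermediate
6 | [4-(dimethoxymethyl)-2-methoxy-6-(methoxymethoxy)phenyl]methanol | COCOc1cc(C(OC)OC)cc(OC)c1CO | intermediate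
7 | 5-(dimethoxymethyl)-1-methoxy-2-[(4-methoxybenzyloxy)methyl]-3-(methoxymethoxy)benzene | COCOc1cc(C(OC)OC)cc(OC)c1COCc1ccc(OC)cc1 | intermediate
8 | [6-(dimethoxymethyl)-4-methoxy-3-[(4-methoxybenzyloxy)methyl]-2-(methoxymethoxy)phenyl]lithium | [Li]c1c(OCOC)c(COCc2ccc(OC)cc2)c(OC)cc1C(OC)OC | intermediate
9 | lithium 2-(dimethoxymethyl)-4-methoxy-5-[(4-methoxybenzyloxy)methyl]-6-(methoxymethoxy)benzoate | [Li+].[O-]C(=O)c1c(OCOC)c(COCc2ccc(OC)cc2)c(OC)cc1C(OC)OC | intermediate
10 | rac-3,7-dihydroxy-5-methoxy-6-[(4-methoxybenzyloxy)methyl]isobenzofuran-1(3H)-one | COc1ccc(COCc2c(OC)cc3c(c2O)C(=O)OC3O)cc1 | intermediate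
11 | (3R)-3-acetoxy-7-hydroxy-5-methoxy-6-[(4-methoxybenzyloxy)methyl]isobenzofuran-1(3H)-one | COc1ccc(COCc2c(OC)cc3c(c2O)C(=O)O[C@H]3OC(C)=O)cc1 | intermediate
12 | (3R)-3-acetoxy-7-(tert-butyldimethylsilyloxy)-5-methoxy-6-[(4-methoxybenzyloxy)methyl]isobenzofuran-1(3H)-one | COc1ccc(COCc2c(OC)cc3c(c2O[Si](C)(C)C(C)(C)C)C(=O)O[C@H]3OC(C)=O)cc1 | intermediate
13 | (3R)-3-acetoxy-7-(tert-butyldimethylsilyloxy)-6-(hydroxymethyl)-5-methoxyisobenzofuran-1(3H)-one | OCc1c(OC)cc2c(c1O[Si](C)(C)C(C)(C)C)C(=O)O[C@H]2OC(C)=O | intermediate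
14 | butane-2,3-dione | CC(=O)C(C)=O | starting material
15 | methyl (triphenylphosphoranylidene)acetate | COC(=O)C=P(c1ccccc1)(c1ccccc1)c1ccccc1 | starting material
16 | methyl (E)-3-methyl-4-oxopent-2-enoate | CC(=O)/C(C)=C/C(=O)OC | intermediate
17 | lithium (E)-5-methoxy-3-methyl-5-oxopenta-1,3-dien-2-olate | [Li+].[O-]C(=C)/C(C)=C/C(=O)OC | intermediate
18 | methyl (E)-7,7,7-trifluoro-3-methyl-4,6-dioxohept-2-enoate | O=C(CC(=O)/C(C)=C/C(=O)OC)C(F)(F)F | intermediate
19 | methyl (E)-5-diazo-3-methyl-4-oxopent-2-enoate | [N-]=[N+]=CC(=O)/C(C)=C/C(=O)OC | intermediate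
20 | (E)-5-diazo-3-methyl-4-oxopent-2-enoic acid | [N-]=[N+]=CC(=O)/C(C)=C/C(=O)O | intermediate
21 | 2-chloro-1,1-dimethoxyethane | COC(CCl)OC | starting material
22 | sodium methoxyacetylide | [Na+].[C-]#COC | intermediate
23 | 1-methoxyprop-1-yne | COC#CC | intermediate
24 | [(3R)-3-acetoxy-7-(tert-butyldimethylsilyloxy)-5-methoxy-1-oxo-1,3-dihydroisobenzofuran-6-yl]methyl (E)-5-diazo-3-methyl-4-oxopent-2-enoate | [N-]=[N+]=CC(=O)/C(C)=C/C(=O)OCc1c(OC)cc2c(c1O[Si](C)(C)C(C)(C)C)C(=O)O[C@H]2OC(C)=O | intermediate
25 | ring-B ester of (E)-3-methyl-5-oxopenta-2,4-dienoic acid (vinylketene) | O=C=C/C(C)=C/C(=O)OCc1c(OC)cc2c(c1O[Si](C)(C)C(C)(C)C)C(=O)O[C@H]2OC(C)=O | intermediate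
26 | ring-B ester of (E)-3-(2-methoxy-3-methyl-4-oxocyclobut-2-en-1-yl)but-2-enoic acid (both configurations at the cyclobutenone sp3 carbon) | COC1=C(C)C(=O)C1/C(C)=C/C(=O)OCc1c(OC)cc2c(c1O[Si](C)(C)C(C)(C)C)C(=O)O[C@H]2OC(C)=O | intermediate
27 | ring-B ester of (2E,4E)-5-methoxy-3,6-dimethyl-7-oxohepta-2,4,6-trienoic acid (dienylketene) | O=C=C(C)/C(OC)=C\C(C)=C\C(=O)OCc1c(OC)cc2c(c1O[Si](C)(C)C(C)(C)C)C(=O)O[C@H]2OC(C)=O | intermediate
28 | ring-B ester of 4-methoxy-3,6-dimethyl-2-oxocyclohexa-3,5-diene-1-carboxylic acid (both configurations at C1 of the dienone) | COC1=C(C)C(=O)C(C(=O)OCc2c(OC)cc3c(c2O[Si](C)(C)C(C)(C)C)C(=O)O[C@H]3OC(C)=O)C(C)=C1 | intermediate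
29 | [(3R)-3-acetoxy-7-(tert-butyldimethylsilyloxy)-5-methoxy-1-oxo-1,3-dihydroisobenzofuran-6-yl]methyl 2-hydroxy-4-methoxy-3,6-dimethylbenzoate | COc1cc(C)c(C(=O)OCc2c(OC)cc3c(c2O[Si](C)(C)C(C)(C)C)C(=O)O[C@H]3OC(C)=O)c(O)c1C | intermediate
30 | [(3R)-3-acetoxy-7-hydroxy-5-methoxy-1-oxo-1,3-dihydroisobenzofuran-6-yl]methyl 2-hydroxy-4-methoxy-3,6-dimethylbenzoate | COc1cc(C)c(C(=O)OCc2c(OC)cc3c(c2O)C(=O)O[C@H]3OC(C)=O)c(O)c1C | intermediate
31 | [(3R)-3,7-dihydroxy-5-methoxy-1-oxo-1,3-dihydroisobenzofuran-6-yl]methyl 2-hydroxy-4-methoxy-3,6-dimethylbenzoate | COc1cc(C)c(C(=O)OCc2c(OC)cc3c(c2O)C(=O)O[C@H]3O)c(O)c1C | target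

**Step count**
Total: 16 steps. Longest linear sequence: 12 steps (steps 1–8 and 13–16, from compound 1); the acid branch (steps 9–11) joins at step 13 and the alkyne (step 12) at step 14.

**Steps most likely to fail**

Step 14. The vinylketene may be lost faster than it is captured by the alkyne: photoisomerisation of the enoate to the (Z)-series followed by internal closure onto the ester carbonyl, ketene oligomerisation, acylation of the newly formed phenol, or stalling at the cyclobutenone stage. The fallback gives up the annulation and brings ring A in ready-made. Purchased methyl 2,4-dihydroxy-3,6-dimethylbenzoate F1 is methylated at the non-chelated 4-OH (MeI, K2CO3, acetone, reflux) to methyl 2-hydroxy-4-methoxy-3,6-dimethylbenzoate F2. Saponification (KOH, aqueous DMSO, 90 °C) gives 2-hydroxy-4-methoxy-3,6-dimethylbenzoic acid F3. F3 is joined to ring-B alcohol 13 by Mitsunobu esterification (PPh3, DIAD, THF, 0 °C), in which the hindered carboxylate acts as the nucleophile at the benzylic carbon. The fallback sets out from 13 and returns to the route at 29.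

Step 16. The enzyme may not accept the bulky diaryl substrate, or a slow reaction may leave time for ring–chain epimerisation of the freed lactol. The fallback replaces biocatalysis by chemoselective aminolysis with an α-nucleophile: hydrazinium acetate in DMF at –20 °C, the standard reagent for acetates on hemiacetal carbons, attacks the acetyl carbonyl (retention at the lactol carbon) and should leave the lactone and the hindered benzoate alone. It is followed by immediate cold, slightly acidic work-up. The fallback sets out from 30 and returns at 31.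

Step 6. Enantio-discrimination by the lipase may be insufficient or of the opposite sense, or lactol racemisation may be slow relative to acylation so that the resolution is not dynamic. The fallback separates enantiomers by chromatography. Lactol 10 is bis-silylated (TBSCl, imidazole, DMF) to rac-3,7-bis(tert-butyldimethylsilyloxy)-5-methoxy-6-[(4-methoxybenzyloxy)methyl]isobenzofuran-1(3H)-one F4. The labile hemiacetal silyl ether is hydrolysed selectively (AcOH/THF/H2O, rt) to rac-7-(tert-butyldimethylsilyloxy)-3-hydroxy-5-methoxy-6-[(4-methoxybenzyloxy)methyl]isobenzofuran-1(3H)-one F5. Acetylation (Ac2O, pyridine, 0 °C) gives rac-3-acetoxy-7-(tert-butyldimethylsilyloxy)-5-methoxy-6-[(4-methoxybenzyloxy)methyl]isobenzofuran-1(3H)-one F6. Preparative chromatography on a chiral stationary phase delivers 12. The (3S)-3-acetoxy-7-(tert-butyldimethylsilyloxy)-5-methoxy-6-[(4-methoxybenzyloxy)methyl]isobenzofuran-1(3H)-one F7 is recycled by hydrazinium acetate in DMF to F5, which racemises and is re-acetylated. The fallback sets out from 10 and returns at 12.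

**Further compounds**
F1 | step 14 | methyl 2,4-dihydroxy-3,6-dimethylbenzoate (purchased) | COC(=O)c1c(C)cc(O)c(C)c1O
F2 | step 14 | methyl 2-hydroxy-4-methoxy-3,6-dimethylbenzoate | COC(=O)c1c(C)cc(OC)c(C)c1O
F3 | step 14 | 2-hydroxy-4-methoxy-3,6-dimethylbenzoic acid | Cc1cc(OC)c(C)c(O)c1C(=O)O
F0 | step 16 | none | none
F4 | step 6 | rac-3,7-bis(tert-butyldimethylsilyloxy)-5-methoxy-6-[(4-methoxybenzyloxy)methyl]isobenzofuran-1(3H)-one | COc1ccc(COCc2c(OC)cc3c(c2O[Si](C)(C)C(C)(C)C)C(=O)OC3O[Si](C)(C)C(C)(C)C)cc1
F5 | step 6 | rac-7-(tert-butyldimethylsilyloxy)-3-hydroxy-5-methoxy-6-[(4-methoxybenzyloxy)methyl]isobenzofuran-1(3H)-one | COc1ccc(COCc2c(OC)cc3c(c2O[Si](C)(C)C(C)(C)C)C(=O)OC3O)cc1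
F6 | step 6 | rac-3-acetoxy-7-(tert-butyldimethylsilyloxy)-5-methoxy-6-[(4-methoxybenzyloxy)methyl]isobenzofuran-1(3H)-one | COc1ccc(COCc2c(OC)cc3c(c2O[Si](C)(C)C(C)(C)C)C(=O)OC3OC(C)=O)cc1
F7 | step 6 | (3S)-3-acetoxy-7-(tert-butyldimethylsilyloxy)-5-methoxy-6-[(4-methoxybenzyloxy)methyl]isobenzofuran-1(3H)-one | COc1ccc(COCc2c(OC)cc3c(c2O[Si](C)(C)C(C)(C)C)C(=O)O[C@@H]3OC(C)=O)cc1
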